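(The constants are those of an exercise; what happens was integrated by code.)

The question was how product and trapped intermediate divide what leaves intermediate B in three vessels.

| setting | north-west | north | south-west |
|---|---|---|---|
| starting material | 0.30 M | 0.30 M (fed, over 24.0 h) | 0.30 M |
| capture agent | 0.0300 M | 0.0300 M | 0.0300 M |
| time | 30 h | 30 h |  |
| remark | a closed flask charged with all of it at once and left for 30 h | all but starting material at the start; starting material goes in evenly over 24.0 h, the run ends at 30 h | one stirred flow tank at steady state, fed with the mixture as stated, mean residence time 30 h |

    capture agent + intermediate B → trapped intermediate (k1 = 0.11 /M/h)
    intermediate A ⇌ intermediate D (K2 = 12, k2 = 0.041 /h)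
    intermediate B ⇌ intermediate E (K3 = 0.59, k3 = 0.012 /h)
    starting material ⇌ intermediate B (K4 = 1.0, k4 = 0.015 /h)
    starting material → intermediate A (k5 = 0.070 /h)
    intermediate B ⇌ intermediate C (K6 = 0.44, k6 = 0.050 /h)
    intermediate C → product (k7 = 0.0044 /h)

1. the set-up with the highest share of product in all that became product or trapped intermediate, at the outlet or at the end ("none" if the first two lie within 2 percentage points) (north-west / north / south-west / none)
2. share of product in all that became product or trapped intermediate, at the outlet or at the end, north-west
3. share of product in all that became product or trapped intermediate, at the outlet or at the end, north
4. share of product in all that became product or trapped intermediate, at the outlet or at the end, south-west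

- the stated concentrations are those of everything mixed, before any reaction; amounts are the same in each set-up
- the feed brings no volume worth counting
- run time (north-west): 30 h

**Two exits.** I held the capture agent at its charge, which makes trapping pseudo-first-order in intermediate B, at 0.00330 /h. Intermediate C has two exits, back to intermediate B and on to product. One over their sum is its catch-up time, 8.47 h. Of each fraction of the charge that enters intermediate C and no longer stands there, 3.73% has become product. With intermediate C caught up, I reckoned 0.565 of product per trapped intermediate (a selectivity factor), a share of 36.1%.

**Turned round.** In the tank, washout is a third exit, which gave a ratio of 0.440 and a share of 30.6%. In my reckoning, for north-west to beat that with intermediate B steady, the run would have to last 38.5 h, longer than its 30 h. With intermediate B steady from the start, I reckoned a ratio of 0.405 for north-west, a share of 28.8%, below the tank. That gap of 1.8 percentage points lies inside the margin, but intermediate B is not charged and had to build up in north-west, so I took that share as a high estimate. The feed in north lasts 24.0 h, longer than the catch-up time, so I put north lowest. I committed to south-west.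

**The forecast.** It said none, with 36% for north-west, 36% for north and 32% for south-west: “batch and fed runs both land near 36%”. Mine differed on both closed flasks and on the choice.

**The result.** The answer was south-west, at 31.8%, against 28.7% in north-west and 24.4% in north. At 30.0 h, intermediate C in north still held 2.40% of the charge. From its trapped intermediate, 0.354%, with the capture agent held at its charge, I reckoned that 5.37% had entered intermediate C, so the catch-up time gives 0.110% of product, and the flask held 0.114%. For a neighbour of north with 0.075 M of capture agent, the same reckoning put 5.21% as entered, with 2.32% standing, which gave a product of 0.108% and a share of 11.1%; the flask gave 11.5%.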